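## The problem

The target is (2S)-6-geranylhesperetin, a flavanone whose dihydropyranone ring C is fused to a phloroglucinol-type ring A. Ring A carries hydroxyls on C5 and C7 and the geranyl chain on C6 between them, and C2 bears the 3-hydroxy-4-methoxyphenyl ring B. The single stereocentre, C2, has no neighbour to take instruction from, so it must be set by a reagent and then defended. It is a p-alkoxybenzylic ether carbon β to the C4 ketone, opened by base through the C3 enolate and ionised by strong acid. The placement of the chain is the second difficulty, because C-geranylation of a 5,7-dihydroxyflavanone or of a simpler phloroglucinol has to choose between C6, C8 and oxygen. The chain has two trisubstituted alkenes, which rule out hydrogenolysis, electrophilic halogen, quinone oxidants and hot acid (which closes the chain onto an ortho phenol). A constructive answer is possible because C8, C7, C6 and everything attached to C6 are the carbon skeleton of geranylacetone, while C8a, C4a and C5 can be the β-carbon, α-carbon and ester carbon of an enoate built into a preformed chiral ring C. A conjugate addition (C8–C8a) and a Claisen condensation (C5–C6) then assemble ring A around the chain, one oxidation level below the arene. The price is a saturated ring A precursor in which O1 is β to carbonyl groups and can be expelled for good, so the dehydrogenation that follows has to be prompt and selective.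

## Retrosynthesis

Flavanone numbering (O1, C2 … C8a) is used for every intermediate.

**Target 16 from protected flavanone 15.** The last bond cut is the acetal O–C bond of a methoxymethyl ether on the ring B hydroxyl. This phenol is the only function that needs masking: it would quench the Lewis acid of the aldol and consume base in the enolate steps. An acetal ether is inert to every base in the route and leaves in dilute acid at room temperature. Compound 15 differs from 16 by this group alone. The forward step must stay below the acidity that protonates the chain alkenes or ionises C2–O1.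

**Arene 15 from trione 12.** Two hydrogens are added back across C4a–C8a, which turns ring A into the 1,3,5-tricarbonyl array of 12. This retro-dehydrogenation converts ring A from a substrate for aromatic substitution into something made by enolate chemistry. C4a is preferred over C8 as the site to functionalise because it is the terminus of the second, less stabilised enolate of 12 and can be addressed selectively (selenide 13, selenoxide 14). The forward reaction must place the leaving group on C4a syn to H8a, must not expel O1 and must leave the alkenes alone.

**Trione 12 from pyranone ester 9 and geranylacetone 10.** The cuts are C5–C6 (Claisen) and C8–C8a (Michael). Other three-plus-three partitions of ring A would either put the chain on an acylating fragment that has to be made, or require a separate C-alkylation. In this one a commercial ketone supplies C6, C7, C8 and the whole chain, and ring C with C2 stays intact in the other partner. The bicyclic 12, with three transient stereocentres, falls to a monocyclic ester with one stereocentre and an achiral ketone. The forward reaction needs the methyl-side enolate of 10 for the addition, the enolate at the chain-bearing carbon for the closure, and conditions under which C3 of 9 is not deprotonated.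

**Pyranone 9 from hydroxy keto ester 7.** O1–C8a and C4a=C8a are cut, removing the one-carbon unit C8a. The active methylene of the β-keto ester (C4a) condenses with a formamide acetal and the δ-hydroxyl closes on the resulting enaminone 8. A cycloaddition route to the pyranone would need the ester introduced afterwards; here the aldol product already carries it. The closure must beat dehydration of the benzylic alcohol and must not break the C2–O bond.

**Hydroxy keto ester 7 from aldehyde 2 and diene 5.** C2–C3 is cut, the only stereogenic bond of the synthesis. The four-carbon dienolate equivalent 5 brings C3, C4, C4a and the ester carbon in one piece, and a chiral titanium binaphtholate sets C2 in a vinylogous Mukaiyama aldol via the silylated adduct 6. Setting the centre by ketone reduction would take three steps for the same result. High facial selectivity on an electron-rich aryl aldehyde is required.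

**Building blocks.** Diene 5 comes from methyl acetoacetate 3 by two silylations through enol ether 4. Aldehyde 2 comes from isovanillin 1 by etherification.

## Roads not taken

**Alternative 1:** C2–C3 would be cut. The diazomethyl ketone A1, an aryl ketone with a ring B benzyl ether ortho to the acyl group, would be decomposed by the dirhodium carboxylate Rh2(PTTL)4, using the enantiomer that delivers the (2S) product. The carbenoid would insert into the benzylic ether C–H bond, forming C2–C3, ring C and the stereocentre in one catalytic event to give the tris-silylated flavanone A2.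
- Merits: ring A is aromatic from the start, so there is no dehydrogenation and no intermediate that can lose O1; the three silyl ethers fall together under fluoride; the stereocentre is made late by catalyst control.
- Weak points: the arene A1 must be bought with its substitution pattern. That means C- versus O-geranylation of a phloroglucinol derivative and then differentiation of three oxygens around the chain, which is the regiochemical problem the chosen plan avoids. The diazo ketone must be made from a doubly ortho-substituted acid. The carbenoid has the ether oxygen within reach, so ylide formation and a 1,2-benzyl shift (contraction to a five-membered ketone) compete with a six-membered insertion, and the chain alkenes are cyclopropanation partners. Enantiocontrol for a terminal diazo ketone closing a six-membered ring is less secure than for the aldol.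
- Comparison: if the insertion were selective this road would be about as short and better in the robustness of its intermediates. The chosen plan sets against that an unambiguous C6 attachment and a stereocentre made by a reaction with a firm record on aryl aldehydes.

**Alternative 2:** O1–C8a would be cut. The secondary benzylic alcohol of triflate A3 would couple with the aryl triflate carbon under Pd(OAc)2, 2-(di-tert-butylphosphino)-1,1'-binaphthyl and Cs2CO3 to close ring C as flavan A4. C2 is retained because its C–O bond is never broken.
- Merits: with C4 at the alcohol level there is no chalcone pathway, so the closure cannot racemise; the stereocentre comes from ordinary carbonyl chemistry; each step is conservative.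
- Weak points: the C4 oxidation-state detour costs protection, deprotection and oxidation. Three methoxymethyl groups must leave in acid at the end, two of them freeing phenols that flank the chain, against one remote group in the chosen plan. The palladium alkoxide of a secondary benzylic alcohol can undergo β-hydride elimination, and the electron-rich, ortho-substituted triflate is a slow partner. A3 again needs a geranylated phloroglucinol with three differentiated oxygens.
- Comparison: safer step by step and free of the fragile trione, but considerably longer and without an answer to the placement of the chain. The chosen plan offers brevity and regiochemistry by construction against a riskier key step.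

**Alternative 3:** Ring A would be cut at C5–C6, C7–C8 and C4a–C5. Irradiation of diazoacetyl pyranone A5 would give a vinylketene by Wolff rearrangement. This would add to the geranyl siloxyalkyne A6 in a [2+2] step, and four-electron ring opening, six-electron closure and tautomerisation would deliver flavanone A7.
- Merits: it shares the logic of the chosen plan, with ring A built onto a chiral ring C and C6 fixed by connectivity. It is better in one respect: the arene is reached directly, so no dehydrogenation is needed and O1 is never β to an enolate in a saturated ring. The two ring A oxygens emerge differentiated.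
- Weak points: A6 is not commercial and needs several steps through a sensitive ynolate. A5 needs a carboxyl at C8a of the chiral pyranone, a longer preparation than that of 9. The ketene can add to the chain alkenes. The light is absorbed by a dihydropyranone next to a benzylic ether, and the thermal stage stresses C2. The vinyl unit is a push–pull enol ether alkene, an unusual partner.
- Comparison: superior in the oxidation state it delivers. The chosen plan sets against it commercial geranylacetone used unchanged, no diazo compounds or photochemistry, and a shorter approach to the key step.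

Key step: step 6

Assumption on the chemistry: (S)-BINOL with Ti(OiPr)4 is taken to direct the diene to the Si face of aldehyde 2 and so to give (5S)-7, by analogy with related binaphthol–titanium additions to aryl aldehydes. If the opposite sense is found (MTPA ester analysis of 7), (R)-BINOL is used and nothing else changes.

Remark: trione 12 and its relatives are drawn as keto tautomers; enol forms are expected to dominate.

## Route

Step 1
Reactants: 1 isovanillin (3-hydroxy-4-methoxybenzaldehyde)
Product: 2 4-methoxy-3-(methoxymethoxy)benzaldehyde
Conditions: MOMCl, iPr2NEt, CH2Cl2, 0 → 23 °C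
Reagents that add atoms: chloromethyl methyl ether, COCCl
Why: Williamson-type O-alkylation of the phenol with an α-chloro ether; the acetal ether is inert to the Lewis acid, amide bases and peroxide used later and leaves in dilute acid.

Step 2
Reactants: 3 methyl acetoacetate
Product: 4 methyl 3-(trimethylsilyloxy)but-2-enoate (E/Z mixture)
Conditions: Me3SiCl, Et3N, hexane, 23 °C
Reagents that add atoms: chlorotrimethylsilane, C[Si](C)(C)Cl
Why: Silyl enol ether formation by O-silylation of the enolised β-keto ester; the double-bond geometry is of no consequence.

Step 3
Reactants: 4 methyl 3-(trimethylsilyloxy)but-2-enoate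
Product: 5 1-methoxy-1,3-bis(trimethylsilyloxy)buta-1,3-diene
Conditions: LiN(iPr)2, THF, −78 °C; Me3SiCl, −78 → 0 °C
Reagents that add atoms: chlorotrimethylsilane, C[Si](C)(C)Cl
Why: Kinetic γ-deprotonation of the vinylogous ester and O-silylation of the dienolate (silyl ketene acetal formation) give the bis-silyl dienol ether, a standard acetoacetate dianion equivalent.

Step 4
Reactants: 2 4-methoxy-3-(methoxymethoxy)benzaldehyde; 5 1-methoxy-1,3-bis(trimethylsilyloxy)buta-1,3-diene
Product: 7 methyl (5S)-5-hydroxy-5-[4-methoxy-3-(methoxymethoxy)phenyl]-3-oxopentanoate, via bis(trimethylsilyl) aldol adduct 6 (not isolated)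
Conditions: Ti(OiPr)4 (10 mol %), (S)-BINOL (10 mol %), 4 Å MS, THF, −78 → 23 °C; then 10% aq. citric acid, THF, 0 °C
Reagents that add atoms: none
Why: Catalytic asymmetric vinylogous Mukaiyama aldol: the titanium binaphtholate binds the aldehyde and shields one face, so the diene terminus should add to the Si face and set the carbinol carbon (the future C2) as S. Cold weak acid then hydrolyses both silyl groups without ionising the electron-rich benzylic alcohol or cleaving the acetal.

Step 5
Reactants: 7 methyl (5S)-5-hydroxy-5-[4-methoxy-3-(methoxymethoxy)phenyl]-3-oxopentanoate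
Product: 9 methyl (2S)-2-[4-methoxy-3-(methoxymethoxy)phenyl]-4-oxo-3,4-dihydro-2H-pyran-5-carboxylate, via dimethylaminomethylene keto ester 8 (not isolated)
Conditions: Me2NCH(OMe)2, PhMe, 23 °C
Reagents that add atoms: N,N-dimethylformamide dimethyl acetal, COC(OC)N(C)C
Why: Knoevenagel-type condensation of the active methylene with the amide acetal gives the enaminone, and the δ-hydroxyl displaces dimethylamine by conjugate addition–elimination (6-endo-trig) to close the dihydropyranone. The C–O bond at the stereocentre is never broken, so 2S follows from 5S.

Step 6
Reactants: 9 methyl (2S)-2-[4-methoxy-3-(methoxymethoxy)phenyl]-4-oxo-3,4-dihydro-2H-pyran-5-carboxylate; 10 geranylacetone [(5E)-6,10-dimethylundeca-5,9-dien-2-one]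
Product: 12 (2S)-6-geranyl-2-[4-methoxy-3-(methoxymethoxy)phenyl]-2,3,4a,6,8,8a-hexahydrochromene-4,5,7-trione (stereoisomer mixture at C4a/C6/C8a), via Michael adduct keto ester 11 (not isolated)
Conditions: 10 (1.15 equiv), LiN(iPr)2 (1.2 equiv), THF, −78 °C; 9, −78 °C; LiN(SiMe3)2 (1.3 equiv), −78 → 0 °C; AcOH, −78 °C
Reagents that add atoms: none
Why: LiN(iPr)2 at −78 °C deprotonates geranylacetone at its methyl group, and this kinetic enolate adds to C8a of pyranone 9, the β-carbon of an enoate that is also activated by the C4 ketone, forming C8–C8a and the chelated lithium enolate of keto ester 11. Because the ester is now part of a stabilised enolate, a second base is supplied: LiN(SiMe3)2 enolises the side-chain ketone reversibly, and only the enolate at the geranyl-bearing carbon can reach the ester, so C5–C6 forms in a 6-(enolendo)-exo-trig Claisen closure that makes the carbocycle destined to become ring A. The closest known reaction type is the consecutive Michael–Claisen synthesis of cyclohexane-1,3-diones from ketone enolates and unsaturated esters, and closure onto the ester of a 1,3-dicarbonyl anion has its model in dimedone-type cyclisations. Loss of methoxide is made irreversible by deprotonation of the triketone, whereas the competing aldol closure onto C4 is reversible and cannot dehydrate without forming a bridgehead alkene. No lasting stereocentre is created: C4a, C6 and C8a arise as a mixture, largely hidden by enolisation, and are erased in step 7, so the only stereochemical demand is that C2 stays untouched. C2 is protected because addition to the doubly activated C8a should outrun C3 deprotonation at −78 °C, and after the addition C4 is held in a stabilised enolate that makes C3–H non-acidic. The regiochemistry (chain on C6, not C8) rests on complete formation of the methyl-side enolate before the acceptor is added. The cold acetic acid quench limits the time the trione dianion spends in base, where loss of O1 from C8a followed by tautomerisation to a resorcinol would be irreversible.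

Step 7
Reactants: 12 (2S)-6-geranyl-2-[4-methoxy-3-(methoxymethoxy)phenyl]-2,3,4a,6,8,8a-hexahydrochromene-4,5,7-trione
Product: 15 (2S)-5,7-dihydroxy-6-[(2E)-3,7-dimethylocta-2,6-dien-1-yl]-2-[4-methoxy-3-(methoxymethoxy)phenyl]-2,3-dihydro-4H-chromen-4-one, via C4a phenylselenide 13 (not isolated), via C4a selenoxide 14 (not isolated)
Conditions: LiN(SiMe3)2 (2.1 equiv), THF, −78 °C; PhSeBr (1.0 equiv), −78 °C; AcOH; then 30% aq. H2O2, pyridine, CH2Cl2, 0 → 23 °C
Reagents that add atoms: none
Why: α-Selenenylation followed by selenoxide syn-elimination: the strongly acidic C6–H of the cyclic 1,3-dione goes first, so the second equivalent of base creates the less stabilised C4=C4a enolate, which should take selenium at C4a on the face of the axial H8a (cis ring fusion, as in alkylations of ring-fusion enolates). The selenoxide then eliminates with H8a below room temperature and the C4a=C8a enedione tautomerises to the 5,7-dihydroxy arene. C2 is not involved, and buffered H2O2 should leave the trisubstituted alkenes alone.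

Step 8
Reactants: 15 (2S)-5,7-dihydroxy-6-[(2E)-3,7-dimethylocta-2,6-dien-1-yl]-2-[4-methoxy-3-(methoxymethoxy)phenyl]-2,3-dihydro-4H-chromen-4-one
Product: 16 (2S)-5,7-dihydroxy-6-[(2E)-3,7-dimethylocta-2,6-dien-1-yl]-2-(3-hydroxy-4-methoxyphenyl)-2,3-dihydro-4H-chromen-4-one (CNP0264411.1)
Conditions: aq. HCl (3 M)/MeOH 1:10, 23 → 40 °C
Reagents that add atoms: none
Why: Acid-catalysed methanolysis of the aryl methoxymethyl acetal; dilute acid near room temperature should stay below the threshold for protonating the chain alkenes or ionising the C2–O1 bond, so chain and configuration are kept.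

## Compound list

(geranyl = (2E)-3,7-dimethylocta-2,6-dien-1-yl)

1 | isovanillin (3-hydroxy-4-methoxybenzaldehyde) | COc1ccc(C=O)cc1O | starting material
2 | 4-methoxy-3-(methoxymethoxy)benzaldehyde | COCOc1cc(C=O)ccc1OC | intermediate
3 | methyl acetoacetate | COC(=O)CC(C)=O | starting material
4 | methyl 3-(trimethylsilyloxy)but-2-enoate (E/Z mixture) | COC(=O)C=C(C)O[Si](C)(C)C | intermediate
5 | 1-methoxy-1,3-bis(trimethylsilyloxy)buta-1,3-diene | COC(O[Si](C)(C)C)=CC(=C)O[Si](C)(C)C | intermediate
6 | methyl (5S)-5-[4-methoxy-3-(methoxymethoxy)phenyl]-3,5-bis(trimethylsilyloxy)pent-2-enoate | COC(=O)C=C(C[C@H](O[Si](C)(C)C)c1ccc(OC)c(OCOC)c1)O[Si](C)(C)C | intermediate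
7 | methyl (5S)-5-hydroxy-5-[4-methoxy-3-(methoxymethoxy)phenyl]-3-oxopentanoate | COC(=O)CC(=O)C[C@H](O)c1ccc(OC)c(OCOC)c1 | intermediate
8 | methyl (5S)-2-[(dimethylamino)methylidene]-5-hydroxy-5-[4-methoxy-3-(methoxymethoxy)phenyl]-3-oxopentanoate | COC(=O)C(=CN(C)C)C(=O)C[C@H](O)c1ccc(OC)c(OCOC)c1 | intermediate
9 | methyl (2S)-2-[4-methoxy-3-(methoxymethoxy)phenyl]-4-oxo-3,4-dihydro-2H-pyran-5-carboxylate | COCOc1cc([C@@H]2CC(=O)C(C(=O)OC)=CO2)ccc1OC | intermediate
10 | geranylacetone, (5E)-6,10-dimethylundeca-5,9-dien-2-one | CC(=O)CC/C=C(\C)CCC=C(C)C | starting material
11 | methyl (6S)-6-[4-methoxy-3-(methoxymethoxy)phenyl]-2-[(5E)-6,10-dimethyl-2-oxoundeca-5,9-dien-1-yl]-4-oxooxane-3-carboxylate (mixture at C2 and C3 of the oxane) | COCOc1cc([C@@H]2CC(=O)C(C(=O)OC)C(CC(=O)CC/C=C(\C)CCC=C(C)C)O2)ccc1OC | intermediate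
12 | (2S)-6-geranyl-2-[4-methoxy-3-(methoxymethoxy)phenyl]-2,3,4a,6,8,8a-hexahydrochromene-4,5,7-trione (mixture at C4a, C6, C8a) | COCOc1cc([C@@H]2CC(=O)C3C(=O)C(C/C=C(\C)CCC=C(C)C)C(=O)CC3O2)ccc1OC | intermediate
13 | (2S)-6-geranyl-2-[4-methoxy-3-(methoxymethoxy)phenyl]-4a-(phenylselanyl)-2,3,4a,6,8,8a-hexahydrochromene-4,5,7-trione | COCOc1cc([C@@H]2CC(=O)C3([Se]c4ccccc4)C(=O)C(C/C=C(\C)CCC=C(C)C)C(=O)CC3O2)ccc1OC | intermediate
14 | (2S)-6-geranyl-2-[4-methoxy-3-(methoxymethoxy)phenyl]-4a-(phenylseleninyl)-2,3,4a,6,8,8a-hexahydrochromene-4,5,7-trione | COCOc1cc([C@@H]2CC(=O)C3([Se](=O)c4ccccc4)C(=O)C(C/C=C(\C)CCC=C(C)C)C(=O)CC3O2)ccc1OC | intermediate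
15 | (2S)-5,7-dihydroxy-6-geranyl-2-[4-methoxy-3-(methoxymethoxy)phenyl]-2,3-dihydro-4H-chromen-4-one | COCOc1cc([C@@H]2CC(=O)c3c(cc(O)c(C/C=C(\C)CCC=C(C)C)c3O)O2)ccc1OC | intermediate
16 | (2S)-5,7-dihydroxy-6-geranyl-2-(3-hydroxy-4-methoxyphenyl)-2,3-dihydro-4H-chromen-4-one (CNP0264411.1) | COc1ccc([C@@H]2CC(=O)c3c(cc(O)c(C/C=C(\C)CCC=C(C)C)c3O)O2)cc1O | target

## Step count and risks

Total step count: 8. Longest linear sequence: 7 steps (3 → 4 → 5 → 7 → 9 → 12 → 15 → 16); the branch from isovanillin 1 is 6 steps long.

**Step 6 (key step).** Three things can go wrong.
- Proton transfer from C3 of 9 to the enolate may compete with conjugate addition. The C3 enolate can expel O1 from C2 and re-close without control, which erodes the configuration.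
- The Claisen closure may stall, because the ester sits in a chelated enolate and is a poor electrophile.
- Longer times or higher temperature then expose the trione dianion to β-elimination of O1 from C8a. Tautomerisation to a resorcinol makes that loss of the ring oxygen irreversible.

Fallback: the two bond formations are separated and base is removed from the first. Ketone 10 is converted with LiN(iPr)2 and Me3SiCl in THF at −78 °C into its kinetic silyl enol ether (5E)-6,10-dimethyl-2-(trimethylsilyloxy)undeca-1,5,9-triene F1. A Mukaiyama–Michael addition of F1 to 9 under catalytic Sc(OTf)3 in CH2Cl2 at −78 °C should give the silylated adduct methyl (6S)-6-[4-methoxy-3-(methoxymethoxy)phenyl]-2-[(5E)-6,10-dimethyl-2-oxoundeca-5,9-dien-1-yl]-4-(trimethylsilyloxy)-5,6-dihydro-2H-pyran-3-carboxylate F2. Aqueous work-up hydrolyses F2 to keto ester 11, now isolated. Compound 11 is closed with Mg(OMe)2 in MeOH at 23 °C, a chelation-controlled Claisen cyclisation in which the magnesium chelates are poor partners for β-elimination. Acidification returns the route at 12.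

**Step 7.** Four things can go wrong.
- Selenium may enter at C6 or at oxygen if the dianion is incompletely formed.
- Selenium may enter anti to H8a, which leaves the selenoxide without a syn hydrogen.
- The C4=C4a enolate may expel O1 before it is trapped.
- Electrophilic selenium released in the elimination may add to the chain alkenes or to C8 of the new electron-rich arene.

Fallback: the chalcogen is replaced by palladium. Trione 12 is silylated exhaustively (Me3SiOTf, Et3N, CH2Cl2, 0 °C) to the trienol ether (2S)-6-geranyl-2-[4-methoxy-3-(methoxymethoxy)phenyl]-4,5,7-tris(trimethylsilyloxy)-3,8a-dihydro-2H-chromene F3. A Saegusa–Ito dehydrosilylation with Pd(OAc)2 in MeCN at 23 °C follows; the palladium enolate can reach H8a from either face. This should give (2S)-6-geranyl-2-[4-methoxy-3-(methoxymethoxy)phenyl]-5,7-bis(trimethylsilyloxy)-2,3-dihydro-4H-chromen-4-one F4, whose silyl ethers are hydrolysed with dilute aqueous citric acid to rejoin the route at 15.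

**Step 4.** Three things can go wrong.
- Facial selectivity may be insufficient or of the opposite sense.
- The electron-rich aldehyde reacts slowly, so an uncatalysed silyl-transfer background reaction may lower the enantiomeric purity.
- Retro-aldol cleavage or benzylic ionisation may occur during desilylation.

Fallback: the stereocentre is set by reduction instead of addition. Aldehyde 2 is homologated by the Roskamp reaction (methyl diazoacetate, catalytic SnCl2, CH2Cl2) to methyl 3-[4-methoxy-3-(methoxymethoxy)phenyl]-3-oxopropanoate F5. Asymmetric transfer hydrogenation with RuCl(p-cymene)[(S,S)-TsDPEN] in HCO2H/Et3N, whose sense for aryl ketones is firmly established, should give methyl (3S)-3-hydroxy-3-[4-methoxy-3-(methoxymethoxy)phenyl]propanoate F6. A crossed Claisen condensation of F6 with excess lithium enolate of methyl acetate (LiN(iPr)2, MeOAc, THF, −78 → −30 °C) returns the route at 7.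

**Step 8.** Three things can go wrong.
- The C2'=C3' alkene may be protonated and close onto the 7-hydroxyl.
- Methanol or HCl may add across the chain alkenes.
- C2–O1 may ionise, with partial loss of configuration.

Fallback: protic solvolysis is replaced by an acetal-to-silyl-ether exchange under amine buffer. Compound 15 is treated with Me3SiOTf and 2,2'-bipyridyl in MeCN at 0 °C, which should convert the methoxymethyl ether (and the free phenols) into silyl ethers and give (2S)-6-geranyl-2-[4-methoxy-3-(trimethylsilyloxy)phenyl]-5,7-bis(trimethylsilyloxy)-2,3-dihydro-4H-chromen-4-one F7. Water at 23 °C then hydrolyses F7 to 16.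

## Further compounds

F1 | step 6 | (5E)-6,10-dimethyl-2-(trimethylsilyloxy)undeca-1,5,9-triene | C=C(O[Si](C)(C)C)CC/C=C(\C)CCC=C(C)C
F2 | step 6 | methyl (6S)-6-[4-methoxy-3-(methoxymethoxy)phenyl]-2-[(5E)-6,10-dimethyl-2-oxoundeca-5,9-dien-1-yl]-4-(trimethylsilyloxy)-5,6-dihydro-2H-pyran-3-carboxylate | COCOc1cc([C@@H]2CC(O[Si](C)(C)C)=C(C(=O)OC)C(CC(=O)CC/C=C(\C)CCC=C(C)C)O2)ccc1OC
F3 | step 7 | (2S)-6-geranyl-2-[4-methoxy-3-(methoxymethoxy)phenyl]-4,5,7-tris(trimethylsilyloxy)-3,8a-dihydro-2H-chromene | COCOc1cc([C@@H]2CC(O[Si](C)(C)C)=C3C(O[Si](C)(C)C)=C(C/C=C(\C)CCC=C(C)C)C(O[Si](C)(C)C)=CC3O2)ccc1OC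
F4 | step 7 | (2S)-6-geranyl-2-[4-methoxy-3-(methoxymethoxy)phenyl]-5,7-bis(trimethylsilyloxy)-2,3-dihydro-4H-chromen-4-one | COCOc1cc([C@@H]2CC(=O)c3c(cc(O[Si](C)(C)C)c(C/C=C(\C)CCC=C(C)C)c3O[Si](C)(C)C)O2)ccc1OC
F5 | step 4 | methyl 3-[4-methoxy-3-(methoxymethoxy)phenyl]-3-oxopropanoate | COC(=O)CC(=O)c1ccc(OC)c(OCOC)c1
F6 | step 4 | methyl (3S)-3-hydroxy-3-[4-methoxy-3-(methoxymethoxy)phenyl]propanoate | COC(=O)C[C@H](O)c1ccc(OC)c(OCOC)c1
F7 | step 8 | (2S)-6-geranyl-2-[4-methoxy-3-(trimethylsilyloxy)phenyl]-5,7-bis(trimethylsilyloxy)-2,3-dihydro-4H-chromen-4-one | COc1ccc([C@@H]2CC(=O)c3c(cc(O[Si](C)(C)C)c(C/C=C(\C)CCC=C(C)C)c3O[Si](C)(C)C)O2)cc1O[Si](C)(C)C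
A1 | alternative 1 | 1-{2,4-bis(tert-butyldimethylsilyloxy)-6-[3-(tert-butyldimethylsilyloxy)-4-methoxybenzyloxy]-3-geranylphenyl}-2-diazoethan-1-one | [N-]=[N+]=CC(=O)c1c(OCc2ccc(OC)c(O[Si](C)(C)C(C)(C)C)c2)cc(O[Si](C)(C)C(C)(C)C)c(C/C=C(\C)CCC=C(C)C)c1O[Si](C)(C)C(C)(C)C
A2 | alternative 1 | (2S)-6-geranyl-5,7-bis(tert-butyldimethylsilyloxy)-2-[3-(tert-butyldimethylsilyloxy)-4-methoxyphenyl]-2,3-dihydro-4H-chromen-4-one | COc1ccc([C@@H]2CC(=O)c3c(cc(O[Si](C)(C)C(C)(C)C)c(C/C=C(\C)CCC=C(C)C)c3O[Si](C)(C)C(C)(C)C)O2)cc1O[Si](C)(C)C(C)(C)C
A3 | alternative 2 | 2-{(3S)-1-(tert-butyldimethylsilyloxy)-3-hydroxy-3-[4-methoxy-3-(methoxymethoxy)phenyl]propyl}-4-geranyl-3,5-bis(methoxymethoxy)phenyl trifluoromethanesulfonate (either C1 epimer of the propyl chain) | COCOc1cc([C@@H](O)CC(O[Si](C)(C)C(C)(C)C)c2c(OS(=O)(=O)C(F)(F)F)cc(OCOC)c(C/C=C(\C)CCC=C(C)C)c2OCOC)ccc1OC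
A4 | alternative 2 | (2S)-4-(tert-butyldimethylsilyloxy)-6-geranyl-5,7-bis(methoxymethoxy)-2-[4-methoxy-3-(methoxymethoxy)phenyl]chromane (either C4 epimer) | COCOc1cc([C@@H]2CC(O[Si](C)(C)C(C)(C)C)c3c(cc(OCOC)c(C/C=C(\C)CCC=C(C)C)c3OCOC)O2)ccc1OC
A5 | alternative 3 | (2S)-2-[3-(tert-butyldimethylsilyloxy)-4-methoxyphenyl]-6-(diazoacetyl)-2,3-dihydro-4H-pyran-4-one | COc1ccc([C@@H]2CC(=O)C=C(C(=O)C=[N+]=[N-])O2)cc1O[Si](C)(C)C(C)(C)C
A6 | alternative 3 | {[(4E)-5,9-dimethyldeca-4,8-dien-1-yn-1-yl]oxy}tri(propan-2-yl)silane | CC(C)=CCC/C(C)=C/CC#CO[Si](C(C)C)(C(C)C)C(C)C
A7 | alternative 3 | (2S)-6-geranyl-5-hydroxy-7-(triisopropylsilyloxy)-2-[3-(tert-butyldimethylsilyloxy)-4-methoxyphenyl]-2,3-dihydro-4H-chromen-4-one | COc1ccc([C@@H]2CC(=O)c3c(cc(O[Si](C(C)C)(C(C)C)C(C)C)c(C/C=C(\C)CCC=C(C)C)c3O)O2)cc1O[Si](C)(C)C(C)(C)C
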